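**Plan**

Numbering: ring A = C1–C6 (C1 carries the chain, C4 = C(Me)OH, C5 = CHBr); diene = C7–C10 (methyl on C7); pyran = O, C11–C15 (C11 = C(Me)O, C14 = CHBr, C15 = CMe2).
Retrosynthesis: C9=C10 is cut first (allylic phosphonate + pyran aldehyde), then C7=C8 (olefination of a methyl ketone at C7), then the C4–OH/C5–Br pair is traced back to a C4=C5 alkene.
Enabling feature: ring A holds C7 and the C4 methyl in a 1,4-relationship with functionality at C4–C5, so it is the para [4+2] adduct of isoprene (C3–C4(Me)=C5–C6) and an acrylate (C1–C2, carbonyl carbon = C7); cutting C1–C6 and C2–C3 leaves two commercial compounds.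
The pyran is cut at O–C15 and C14–Br back to (S)-linalool. Forward: ring A is closed (step 1), converted into the protected cis-bromohydrin ketone (steps 2–6) and extended to C9 (steps 7–9); the pyran aldehyde is made (steps 10–11); the halves are joined (step 12) and the silyl ether is removed (step 13).
Stereochemistry: C1 from the chiral oxazaborolidinium catalyst; C4 and C5 relayed from C1 (trans-diaxial epoxide hydrolysis, then SN2 inversion at C5); C11 from (S)-linalool; C14 from anti bromoetherification with separation of the trans isomer; both alkenes E from phosphonate olefinations.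

Key step: step 1

Assumption: the catalyst from (S)-α,α-diphenylprolinol is taken to leave the Cα Si face of the bound acrylate open and so to give the 1R adduct; if the sense is the reverse, the catalyst from (R)-diphenylprolinol is used with no other change.
Assumption: (S)-(+)-linalool is taken to be purchasable in high enantiomeric purity; any (R) material would surface after step 12 as a separable diastereomer.

**Route**

Step 1
Reactants: 1 isoprene; 2 2,2,2-trifluoroethyl acrylate
Product: 3 2,2,2-trifluoroethyl (1R)-4-methylcyclohex-3-ene-1-carboxylate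
Conditions: N-protonated (S)-B-(o-tolyl)-α,α-diphenylprolinol oxazaborolidine as its triflimide salt, [C24H25BNO][N(SO2CF3)2] (10 mol %, formed in situ from the oxazaborolidine and HN(SO2CF3)2), CH2Cl2, −20 °C → 23 °C
Reagents that add atoms: none
Why: Binding of the acrylate carbonyl to the cationic boron lowers its LUMO, and isoprene adds in a concerted, asynchronous, suprafacial [4+2] cycloaddition; the closest known reaction type is the oxazaborolidinium-catalysed Diels–Alder reaction of acrylates with 2-substituted butadienes. Ring A closes as a six-membered carbocycle in this single cycloaddition, the C2–C3 bond (acrylate β-carbon to the isoprene CH2 next to the methyl-bearing carbon) forming ahead of C1–C6. The one new stereocentre, C1, is set by the catalyst: in the s-trans complex one face of the acrylate lies against a phenyl group of the diphenylprolinol unit, so the diene should add to the open Cα Si face and give the 1R ester. Para regiochemistry is required and is secured by the larger terminal HOMO coefficient that the 2-methyl group gives isoprene, which places C1 and the C4 methyl 1,4 to each other. The electron-poor trifluoroethyl ester supplies the reactivity an unactivated diene needs, and the C4=C5 alkene left behind is the handle for the bromohydrin.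

Step 2
Reactants: 3 2,2,2-trifluoroethyl (1R)-4-methylcyclohex-3-ene-1-carboxylate
Product: 5 1-[(1R)-4-methylcyclohex-3-en-1-yl]ethan-1-one, via Weinreb amide 4 (not isolated)
Conditions: MeNH(OMe)·HCl, i-PrMgCl, THF, −20 °C; then MeMgBr, 0 °C; aq. NH4Cl
Reagents that add atoms: methylmagnesium bromide, C[Mg]Br
Why: The magnesium amide of N,O-dimethylhydroxylamine acylates on the activated ester, and the chelated tetrahedral adduct of the resulting amide with MeMgBr releases the ketone only on work-up (Weinreb ketone synthesis), so neither over-addition nor enolisation at C1 is expected.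

Step 3
Reactants: 5 1-[(1R)-4-methylcyclohex-3-en-1-yl]ethan-1-one
Product: 8 1-[(1R,3S,4S)-3,4-dihydroxy-4-methylcyclohexyl]ethan-1-one, via trans-epoxide 6 (not isolated), via cis-epoxide 7 (not isolated)
Conditions: mCPBA, NaHCO3, CH2Cl2, 0 °C; aqueous wash; then crude epoxides, HClO4 (cat.), THF/H2O, 0 °C → 23 °C
Reagents that add atoms: 3-chloroperoxybenzoic acid, OOC(=O)c1cccc(Cl)c1; water, O
Why: Prilezhaev epoxidation of the trisubstituted alkene (the ketone is untouched at 0 °C under buffering) is not face-selective, but acid hydrolysis opens both epoxides anti and trans-diaxially (Fürst–Plattner rule), 6 at the tertiary C4 and 7 at C5, so both should converge on the one diaxial diol with C4–OH cis and C5–OH trans to the acetyl group, as the two limonene oxides converge on one diol.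

Step 4
Reactants: 8 1-[(1R,3S,4S)-3,4-dihydroxy-4-methylcyclohexyl]ethan-1-one
Product: 10 1-[(3aS,5R,7aS)-7a-methyl-2,2-dioxidohexahydro-1,3,2-benzodioxathiol-5-yl]ethan-1-one (trans-fused cyclic sulfate), via cyclic sulfite 9 (not isolated)
Conditions: SOCl2, Et3N, CH2Cl2, 0 °C; then RuCl3·xH2O (cat.), NaIO4, MeCN/H2O, 0 °C
Reagents that add atoms: thionyl chloride, O=S(Cl)Cl; sodium periodate, [Na+].[O-]I(=O)(=O)=O
Why: Cyclic sulfite formation followed by RuO4-catalysed oxidation is the standard two-stage cyclic sulfate synthesis and is feasible for a trans-cyclohexane-1,2-diol once the ring flips to the diequatorial chair; the ketone is inert and no stereocentre is touched.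

Step 5
Reactants: 10 trans-fused cyclic sulfate
Product: 12 1-[(1R,3R,4S)-3-bromo-4-hydroxy-4-methylcyclohexyl]ethan-1-one, via lithium sulfate monoester 11 (not isolated)
Conditions: LiBr, THF, 23 → 40 °C; then H2SO4 (cat.), H2O (2 equiv), THF, 23 °C
Reagents that add atoms: lithium bromide, [Li+].[Br-]
Why: Bromide opens the activated cyclic sulfate by SN2 at the secondary C5 (the tertiary C4 has no accessible rear side), inverting C5 so that bromine ends cis to the C4 oxygen, and acid hydrolysis of the tertiary sulfate monoester goes by S–O cleavage and so retains C4.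

Step 6
Reactants: 12 1-[(1R,3R,4S)-3-bromo-4-hydroxy-4-methylcyclohexyl]ethan-1-one
Product: 13 1-[(1R,3R,4S)-3-bromo-4-methyl-4-(triethylsilyloxy)cyclohexyl]ethan-1-one
Conditions: Et3SiOTf, 2,6-lutidine, CH2Cl2, −78 → 0 °C
Reagents that add atoms: triethylsilyl trifluoromethanesulfonate, CC[Si](CC)(CC)OS(=O)(=O)C(F)(F)F
Why: Silyl triflate silylation of the hindered tertiary alcohol masks it for the basic steps ahead (an alkoxide next to the cis bromide could trigger semipinacol ring contraction), and at low temperature with 2,6-lutidine the methyl ketone should not be converted into an enol ether.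

Step 7
Reactants: 13 1-[(1R,3R,4S)-3-bromo-4-methyl-4-(triethylsilyloxy)cyclohexyl]ethan-1-one
Product: 14 ethyl (2E)-3-[(1R,3R,4S)-3-bromo-4-methyl-4-(triethylsilyloxy)cyclohexyl]but-2-enoate
Conditions: (EtO)2P(O)CH2CO2Et, NaH, THF, 0 → 60 °C
Reagents that add atoms: triethyl phosphonoacetate, CCOC(=O)CP(=O)(OCC)OCC
Why: Horner–Wadsworth–Emmons olefination of the α-branched methyl ketone should favour the E enoate (ring trans to the ester), the minor Z isomer being removed by chromatography; the equatorial bromide has no antiperiplanar hydrogen for elimination, and any enolisation at C1 is self-correcting because the all-equatorial isomer is the more stable one.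

Step 8
Reactants: 14 ethyl (2E)-3-[(1R,3R,4S)-3-bromo-4-methyl-4-(triethylsilyloxy)cyclohexyl]but-2-enoate
Product: 15 (2E)-3-[(1R,3R,4S)-3-bromo-4-methyl-4-(triethylsilyloxy)cyclohexyl]but-2-en-1-ol
Conditions: i-Bu2AlH, CH2Cl2, −78 °C; aq. potassium sodium tartrate
Reagents that add atoms: none
Why: Reduction of the enoate with i-Bu2AlH at −78 °C is 1,2-selective and leaves the secondary bromide, the silyl ether and the alkene geometry untouched.

Step 9
Reactants: 15 (2E)-3-[(1R,3R,4S)-3-bromo-4-methyl-4-(triethylsilyloxy)cyclohexyl]but-2-en-1-ol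
Product: 17 diethyl {(2E)-3-[(1R,3R,4S)-3-bromo-4-methyl-4-(triethylsilyloxy)cyclohexyl]but-2-en-1-yl}phosphonate, via allylic bromide 16 (not isolated)
Conditions: MsCl, Et3N, THF, −40 °C; LiBr, 0 °C; then crude bromide, P(OEt)3 (neat), 90 °C
Reagents that add atoms: triethyl phosphite, CCOP(OCC)OCC
Why: The primary allylic mesylate is displaced by bromide in an SN2 reaction without allylic transposition, and the Michaelis–Arbuzov reaction of the allylic bromide gives the phosphonate with the E alkene intact, the secondary ring bromide being far less reactive.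

Step 10
Reactants: 18 (S)-linalool
Product: 19 (3R,6S)-3-bromo-6-ethenyl-2,2,6-trimethyloxane (bromine trans to the vinyl group)
Conditions: 2,4,4,6-tetrabromocyclohexa-2,5-dien-1-one, MeNO2, 0 → 23 °C, dark; chromatography
Reagents that add atoms: 2,4,4,6-tetrabromocyclohexa-2,5-dien-1-one, O=C1C(Br)=CC(Br)(Br)C=C1Br
Why: Bromonium formation at the electron-rich trisubstituted alkene and Markovnikov capture at the tertiary carbon by the tertiary hydroxyl (6-endo bromoetherification, anti addition) close the pyran with C11 untouched; C14 is expected as both epimers together with some 5-exo ether, so the trans isomer (bromine and vinyl both equatorial) is isolated by chromatography.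

Step 11
Reactants: 19 (3R,6S)-3-bromo-6-ethenyl-2,2,6-trimethyloxane
Product: 20 (2S,5R)-5-bromo-2,6,6-trimethyloxane-2-carbaldehyde
Conditions: O3, CH2Cl2, −78 °C; then PPh3, −78 → 23 °C
Reagents that add atoms: ozone, [O-][O+]=O
Why: Ozonolysis with reductive work-up cleaves the only alkene to the non-enolisable α-alkoxy aldehyde, leaving the C–Br bond and both stereocentres unaffected.

Step 12
Reactants: 17 diethyl {(2E)-3-[(1R,3R,4S)-3-bromo-4-methyl-4-(triethylsilyloxy)cyclohexyl]but-2-en-1-yl}phosphonate; 20 (2S,5R)-5-bromo-2,6,6-trimethyloxane-2-carbaldehyde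
Product: 21 {[(1S,2R,4R)-2-bromo-4-[(2E,4E)-5-[(2S,5R)-5-bromo-2,6,6-trimethyloxan-2-yl]penta-2,4-dien-2-yl]-1-methylcyclohexyl]oxy}triethylsilane
Conditions: KN(SiMe3)2, THF, −78 °C; then 20, −78 → 23 °C
Reagents that add atoms: none
Why: Horner–Wadsworth–Emmons olefination of the allylic phosphonate anion (attack through the α-carbon, the γ-carbon being fully substituted) with the non-enolisable aldehyde should give C9=C10 as the E alkene by reversible addition and syn-elimination of phosphate, the C7=C8 geometry being kept at low temperature and both secondary bromides inert to the hindered amide base at −78 °C.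

Step 13
Reactants: 21 triethylsilyl ether of the target
Product: 22 (1S,2R,4R)-2-bromo-4-[(2E,4E)-5-[(2S,5R)-5-bromo-2,6,6-trimethyloxan-2-yl]penta-2,4-dien-2-yl]-1-methylcyclohexan-1-ol (CNP0199463.1)
Conditions: HF·pyridine, pyridine, THF, 0 → 23 °C
Reagents that add atoms: none
Why: Fluoride cleaves the tertiary triethylsilyl ether, the pyridine buffer keeps the medium from ionising the dienylic C11–O bond or protonating the diene, and no alkoxide is generated next to the bromide.

**Compound list**

1 | isoprene (2-methylbuta-1,3-diene) | C=CC(C)=C | starting material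
2 | 2,2,2-trifluoroethyl acrylate | C=CC(=O)OCC(F)(F)F | starting material
3 | 2,2,2-trifluoroethyl (1R)-4-methylcyclohex-3-ene-1-carboxylate | CC1=CC[C@@H](CC1)C(=O)OCC(F)(F)F | intermediate
4 | (1R)-N-methoxy-N,4-dimethylcyclohex-3-ene-1-carboxamide (Weinreb amide) | CC1=CC[C@@H](CC1)C(=O)N(C)OC | intermediate
5 | 1-[(1R)-4-methylcyclohex-3-en-1-yl]ethan-1-one | CC1=CC[C@@H](CC1)C(C)=O | intermediate
6 | 1-[(1S,3R,6R)-6-methyl-7-oxabicyclo[4.1.0]heptan-3-yl]ethan-1-one (trans-epoxide, oxirane oxygen anti to acetyl) | CC(=O)[C@@H]1CC[C@@]2(C)O[C@H]2C1 | intermediate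
7 | 1-[(1R,3R,6S)-6-methyl-7-oxabicyclo[4.1.0]heptan-3-yl]ethan-1-one (cis-epoxide, oxirane oxygen syn to acetyl) | CC(=O)[C@@H]1CC[C@]2(C)O[C@@H]2C1 | intermediate
8 | 1-[(1R,3S,4S)-3,4-dihydroxy-4-methylcyclohexyl]ethan-1-one | CC(=O)[C@@H]1CC[C@](C)(O)[C@@H](O)C1 | intermediate
9 | 1-[(3aS,5R,7aS)-7a-methyl-2-oxidohexahydro-1,3,2-benzodioxathiol-5-yl]ethan-1-one (cyclic sulfite, both sulfur epimers) | CC(=O)[C@@H]1CC[C@]2(C)OS(=O)O[C@H]2C1 | intermediate
10 | 1-[(3aS,5R,7aS)-7a-methyl-2,2-dioxidohexahydro-1,3,2-benzodioxathiol-5-yl]ethan-1-one (cyclic sulfate) | CC(=O)[C@@H]1CC[C@]2(C)OS(=O)(=O)O[C@H]2C1 | intermediate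
11 | lithium (1S,2R,4R)-4-acetyl-2-bromo-1-methylcyclohexyl sulfate | CC(=O)[C@@H]1CC[C@](C)(OS(=O)(=O)[O-])[C@H](Br)C1.[Li+] | intermediate
12 | 1-[(1R,3R,4S)-3-bromo-4-hydroxy-4-methylcyclohexyl]ethan-1-one | CC(=O)[C@@H]1CC[C@](C)(O)[C@H](Br)C1 | intermediate
13 | 1-[(1R,3R,4S)-3-bromo-4-methyl-4-(triethylsilyloxy)cyclohexyl]ethan-1-one | CC(=O)[C@@H]1CC[C@](C)(O[Si](CC)(CC)CC)[C@H](Br)C1 | intermediate
14 | ethyl (2E)-3-[(1R,3R,4S)-3-bromo-4-methyl-4-(triethylsilyloxy)cyclohexyl]but-2-enoate | CCOC(=O)/C=C(\C)[C@@H]1CC[C@](C)(O[Si](CC)(CC)CC)[C@H](Br)C1 | intermediate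
15 | (2E)-3-[(1R,3R,4S)-3-bromo-4-methyl-4-(triethylsilyloxy)cyclohexyl]but-2-en-1-ol | OC/C=C(\C)[C@@H]1CC[C@](C)(O[Si](CC)(CC)CC)[C@H](Br)C1 | intermediate
16 | {[(1S,2R,4R)-2-bromo-4-[(2E)-4-bromobut-2-en-2-yl]-1-methylcyclohexyl]oxy}triethylsilane (allylic bromide) | BrC/C=C(\C)[C@@H]1CC[C@](C)(O[Si](CC)(CC)CC)[C@H](Br)C1 | intermediate
17 | diethyl {(2E)-3-[(1R,3R,4S)-3-bromo-4-methyl-4-(triethylsilyloxy)cyclohexyl]but-2-en-1-yl}phosphonate | CCOP(=O)(OCC)C/C=C(\C)[C@@H]1CC[C@](C)(O[Si](CC)(CC)CC)[C@H](Br)C1 | intermediate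
18 | (S)-linalool, (3S)-3,7-dimethylocta-1,6-dien-3-ol | C=C[C@@](C)(O)CCC=C(C)C | starting material
19 | (3R,6S)-3-bromo-6-ethenyl-2,2,6-trimethyloxane | C=C[C@]1(C)CC[C@@H](Br)C(C)(C)O1 | intermediate
20 | (2S,5R)-5-bromo-2,6,6-trimethyloxane-2-carbaldehyde | O=C[C@]1(C)CC[C@@H](Br)C(C)(C)O1 | intermediate
21 | {[(1S,2R,4R)-2-bromo-4-[(2E,4E)-5-[(2S,5R)-5-bromo-2,6,6-trimethyloxan-2-yl]penta-2,4-dien-2-yl]-1-methylcyclohexyl]oxy}triethylsilane | C/C(=C\C=C\[C@]1(C)CC[C@@H](Br)C(C)(C)O1)[C@@H]1CC[C@](C)(O[Si](CC)(CC)CC)[C@H](Br)C1 | intermediate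
22 | (1S,2R,4R)-2-bromo-4-[(2E,4E)-5-[(2S,5R)-5-bromo-2,6,6-trimethyloxan-2-yl]penta-2,4-dien-2-yl]-1-methylcyclohexan-1-ol | C/C(=C\C=C\[C@]1(C)CC[C@@H](Br)C(C)(C)O1)[C@@H]1CC[C@](C)(O)[C@H](Br)C1 | target

**Step count and risks**

Total: 13 steps. Longest linear sequence: 11 steps (steps 1–9, 12, 13).

Steps most likely to fail:

1. Step 10. The bromonium ion may be captured through the five-membered (5-exo) mode, and the remote C11 centre discriminates poorly between the two alkene faces, so the trans 6-endo ether could be a minor part of the mixture. The fallback sets out from 18 and comes back at 19, replacing bromonium chemistry by alkoxymercuration. Hg(OCOCF3)2 in MeNO2 at −20 °C, followed by aqueous KBr, should give the organomercurial [(3R,6S)-6-ethenyl-2,2,6-trimethyloxan-3-yl]mercury bromide F1. Alkoxymercuration is reversible and places oxygen on the tertiary carbon, so only the six-membered ether should form, and the trans isomer can be separated at this stage. Cleavage of the C–Hg bond with Br2 and LiBr in pyridine at 0 °C in the dark, a polar bromodemercuration expected to proceed largely with retention and faster than addition to the hindered vinyl group, then returns to 19.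

2. Step 5. Ionisation at the tertiary C4–O bond or elimination may compete with SN2 inversion at C5, whose rear side in the trans-fused sulfate is screened by the quaternary C4 and by the axial acetyl-bearing C1. The fallback sets out from 2 and comes back at 12, building the cis-bromohydrin by carbonyl addition instead of displacement while keeping the same cycloaddition. Under the conditions of step 1, 2 and 2-(triisopropylsilyloxy)buta-1,3-diene F2 (from methyl vinyl ketone, i-Pr3SiOTf, Et3N) should give 2,2,2-trifluoroethyl (1R)-4-(triisopropylsilyloxy)cyclohex-3-ene-1-carboxylate F3. Amidation (MeNH(OMe)·HCl, i-PrMgCl, THF, −20 °C) gives (1R)-N-methoxy-N-methyl-4-(triisopropylsilyloxy)cyclohex-3-ene-1-carboxamide F4. N-Bromosuccinimide in THF at −78 °C brominates the enol ether carbon (C5), and after equilibration with a trace of HBr the cis isomer with equatorial bromine, (1R,3R)-3-bromo-N-methoxy-N-methyl-4-oxocyclohexane-1-carboxamide F5, is taken on. Excess MeMgBr (THF, −78 → 0 °C) then adds equatorially to the ring ketone, the classical route from α-haloketones to cis-halohydrins, and converts the amide into the methyl ketone, giving 12.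

3. Step 12. Addition of the bulky phosphonate anion to the α-quaternary aldehyde may be slow, and a long-lived delocalised allyl anion may lose the C7=C8 geometry or react through the γ-carbon. The fallback sets out from 15 and comes back at 21, using a Julia–Kocienski olefination under Barbier conditions so that the anion is trapped as it forms. Mitsunobu reaction of 15 with 1-phenyl-1H-tetrazole-5-thiol (PPh3, diisopropyl azodicarboxylate, THF, 0 °C) gives 5-{[(2E)-3-[(1R,3R,4S)-3-bromo-4-methyl-4-(triethylsilyloxy)cyclohexyl]but-2-en-1-yl]sulfanyl}-1-phenyl-1H-tetrazole F6. Oxidation at sulfur with (NH4)6Mo7O24·4H2O and H2O2 in EtOH gives the sulfone 5-{[(2E)-3-[(1R,3R,4S)-3-bromo-4-methyl-4-(triethylsilyloxy)cyclohexyl]but-2-en-1-yl]sulfonyl}-1-phenyl-1H-tetrazole F7. KN(SiMe3)2 is then added at −78 °C to a mixture of this sulfone and 20 in 1,2-dimethoxyethane; addition, Smiles rearrangement and loss of SO2 and the tetrazolone should deliver 21. The C9=C10 geometry from allylic sulfones depends on the aldehyde, so an E/Z separation may be needed.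

Further compounds
F1 | step 10 | [(3R,6S)-6-ethenyl-2,2,6-trimethyloxan-3-yl]mercury bromide | C=C[C@]1(C)CC[C@@H]([Hg]Br)C(C)(C)O1
F2 | step 5 | 2-(triisopropylsilyloxy)buta-1,3-diene | C=CC(=C)O[Si](C(C)C)(C(C)C)C(C)C
F3 | step 5 | 2,2,2-trifluoroethyl (1R)-4-(triisopropylsilyloxy)cyclohex-3-ene-1-carboxylate | FC(F)(F)COC(=O)[C@H]1CC=C(O[Si](C(C)C)(C(C)C)C(C)C)CC1
F4 | step 5 | (1R)-N-methoxy-N-methyl-4-(triisopropylsilyloxy)cyclohex-3-ene-1-carboxamide | CON(C)C(=O)[C@H]1CC=C(O[Si](C(C)C)(C(C)C)C(C)C)CC1
F5 | step 5 | (1R,3R)-3-bromo-N-methoxy-N-methyl-4-oxocyclohexane-1-carboxamide | CON(C)C(=O)[C@@H]1CCC(=O)[C@H](Br)C1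
F6 | step 12 | 5-{[(2E)-3-[(1R,3R,4S)-3-bromo-4-methyl-4-(triethylsilyloxy)cyclohexyl]but-2-en-1-yl]sulfanyl}-1-phenyl-1H-tetrazole | C/C(=C\CSc1nnnn1-c1ccccc1)[C@@H]1CC[C@](C)(O[Si](CC)(CC)CC)[C@H](Br)C1
F7 | step 12 | 5-{[(2E)-3-[(1R,3R,4S)-3-bromo-4-methyl-4-(triethylsilyloxy)cyclohexyl]but-2-en-1-yl]sulfonyl}-1-phenyl-1H-tetrazole | C/C(=C\CS(=O)(=O)c1nnnn1-c1ccccc1)[C@@H]1CC[C@](C)(O[Si](CC)(CC)CC)[C@H](Br)C1
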